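**Strategy.** The route treats the nine-membered oxacycle (bridging oxygen, C3–C10) as an eight-membered cyclic acetal (oxygen, C3–C9) into which C10 is inserted. This is possible because C9 carries an oxygen and can therefore migrate. A rhodium carbene at C10 (α to the C1 ketone, tethered to C3) is trapped by the ring oxygen, and a Stevens [1,2]-shift of C9 from O to C10 follows. In one operation this closes the five-membered oxacycle, expands the oxocane to the oxonane, creates the ten-membered carbocycle C1–C10 and sets quaternary C10. The precursor is a bridged pseudo-ester (C9 acylal of the C12 acid) built by glycosylation and ring-closing metathesis. C4=C5 and both methylene esters are kept latent until the last step.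

Key step: step 14

Remarks and assumptions:
- Numbering is germacrane-type: C1 furanone C=O, C2 furanone CH, C3 furanone O–C=, C4 C(CH3)=, C5 =CH, C6 lactone O–CH, C7, C8 CH–O-methacrylate, C9 CH–OAc, C10 C(CH3)–O, C11 C(=CH2), C12 lactone C=O. Ob is the oxygen bridging C3 and C10.
- The target is taken as (6R,7S,8S,9S,10S), as in the SMILES.
- C11 in compounds 9–22 is a mixture of epimers of no consequence (left undefined in the SMILES); C9 of lactol 12 is an anomeric mixture.
- Compounds 1 and 7 are taken as purchased.

Step 1
Reactants: 1 3-[(4-methoxybenzyl)oxy]propanal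
Product: 2 (3S,4R)-1-[(4-methoxybenzyl)oxy]-4-methylhex-5-en-3-ol
Conditions: (E)-crotyl-B(Ipc)2 [made in the flask from (E)-but-2-ene, KOtBu, n-BuLi, (+)-Ipc2BOMe, BF3·OEt2], THF, −78 °C; then NaOH, H2O2
Reagents that add atoms: (E)-crotyldiisopinocampheylborane, C/C=C/CB([C@H]1C[C@H]2C[C@@H]([C@@H]1C)C2(C)C)[C@H]1C[C@H]2C[C@@H]([C@@H]1C)C2(C)C
Why: Brown crotylboration through a chair six-membered transition state should give the anti adduct, and the isopinocampheyl groups derived from (−)-α-pinene should direct attack to the aldehyde face that gives the (3S) carbinol at C3, which later fixes C10.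

Step 2
Reactants: 3 acrolein; 4 tert-butyl acrylate
Product: 5 tert-butyl 3-hydroxy-2-methylidenepent-4-enoate (racemic)
Conditions: DABCO (cat.), dioxane/H2O, rt
Reagents that add atoms: none
Why: Morita–Baylis–Hillman reaction, in which the DABCO-derived acrylate enolate adds 1,2 to acrolein and the amine is then eliminated; the carbinol centre is removed in step 3.

Step 3
Reactants: 5 tert-butyl 3-hydroxy-2-methylidenepent-4-enoate
Product: 6 tert-butyl (2Z)-2-(bromomethyl)penta-2,4-dienoate
Conditions: NBS, Me2S, CH2Cl2, 0 °C to rt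
Reagents that add atoms: N-bromosuccinimide, O=C1CCC(=O)N1Br
Why: Allylic bromination with transposition (SN2' attack of bromide on the alkoxysulfonium salt) should give the conjugated (2Z)-bromide, the usual outcome for Baylis–Hillman alcohols.

Step 4
Reactants: 6 tert-butyl (2Z)-2-(bromomethyl)penta-2,4-dienoate; 7 (R)-2,2-dimethyl-1,3-dioxolane-4-carbaldehyde
Product: 8 tert-butyl (3R,4S)-4-[(4R)-2,2-dimethyl-1,3-dioxolan-4-yl]-3-ethenyl-4-hydroxy-2-methylidenebutanoate
Conditions: indium powder, THF/H2O, rt
Reagents that add atoms: none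
Why: Barbier-type indium allylation, in which the allylindium reacts at its γ-carbon through a chair transition state so that the (Z)-reagent should give the C7/C8 syn adduct, while Felkin–Anh approach anti to the dioxolane C–O bond sets C8; the tert-butyl ester prevents lactonisation.

Step 5
Reactants: 8 Barbier adduct
Product: 9 tert-butyl (3R,4S)-4-[(4R)-2,2-dimethyl-1,3-dioxolan-4-yl]-3-ethenyl-4-hydroxy-2-[(phenylsulfonyl)methyl]butanoate (C2 epimers)
Conditions: PhSO2Na, AcOH, DMF, rt
Reagents that add atoms: sodium benzenesulfinate, [Na+].[O-]S(=O)c1ccccc1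
Why: Conjugate (sulfa-Michael) addition to the 2-substituted acrylate masks the exocyclic methylene as a β-sulfonyl ester that is inert to diazoethane, metal carbenes and peracid; the new centre at C11 is removed in step 16.

Step 6
Reactants: 9 sulfone alcohol
Product: 10 2-bromo-2-methylpropanoate ester of 9 at the C8 oxygen
Conditions: BrC(CH3)2COBr, pyridine, DMAP (cat.), CH2Cl2, 0 °C to rt
Reagents that add atoms: 2-bromo-2-methylpropanoyl bromide, CC(C)(Br)C(Br)=O
Why: DMAP-catalysed acylation of the secondary alcohol installs a latent methacrylate that has no Michael-acceptor double bond and can act as the participating group in step 8.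

Step 7
Reactants: 10 bromo ester acetonide
Product: 12 lactol (pseudo-acid) 6-hydroxy-δ-lactone with the C8 bromo ester and C7 vinyl group trans, via aldehyde ester 11 (not isolated)
Conditions: H5IO6, EtOAc, rt; then TFA/CH2Cl2, 0 °C to rt
Reagents that add atoms: none
Why: Periodic acid hydrolyses the terminal acetonide and cleaves the diol to the C9 aldehyde (glycol cleavage), and acidolysis of the tert-butyl ester frees the C12 acid, which should close onto the 5-oxo group as the six-membered lactol (ring-chain tautomerism); the anomeric mixture at C9 converges in step 8.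

Step 8
Reactants: 12 lactol; 2 (3S,4R)-1-[(4-methoxybenzyl)oxy]-4-methylhex-5-en-3-ol
Product: 13 acylal (pseudo-ester) with the C3 oxygen of 2 on C9, trans to the C8 ester and cis to the C7 vinyl group
Conditions: Ph2SO, Tf2O, 2-chloropyridine, CH2Cl2, −40 °C; then 2, −40 to 0 °C
Reagents that add atoms: none
Why: Dehydrative glycosylation, in which the lactol hydroxyl is activated as an oxosulfonium leaving group and neighbouring-group participation of the C8 ester carbonyl should direct alcohol 2 to the opposite face of C9, giving the 1,2-trans acylal needed for ring closure.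

Step 9
Reactants: 13 acylal diene
Product: 14 bridged (5Z)-2,10-dioxabicyclo[5.3.1]undec-5-en-9-one (eight-membered ring Ob, C3–C9 with (Z)-C5=C6)
Conditions: second-generation Grubbs catalyst, CH2Cl2 (high dilution), 40 °C
Reagents that add atoms: none
Why: Ring-closing metathesis of the two monosubstituted alkenes, which sit cis-1,3 on the lactone ring, should close the eight-membered ring; only the (Z)-alkene fits, and loss of ethene drives the reaction.

Step 10
Reactants: 14 bridged alkene
Product: 15 C5–C6 epoxide of 14 (oxygen on the convex face)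
Conditions: mCPBA, NaHCO3, CH2Cl2, 0 °C
Reagents that add atoms: mCPBA (3-chloroperoxybenzoic acid), OOC(=O)c1cccc(Cl)c1
Why: Prilezhaev epoxidation of the only electron-rich double bond should occur on the convex face of the bicyclo[5.3.1] skeleton, away from the lactone bridge, which places the oxygen at C6 with the configuration of the later lactone oxygen.

Step 11
Reactants: 15 epoxide
Product: 16 primary alcohol (C1–OH)
Conditions: DDQ, CH2Cl2/pH 7 buffer, 0 °C to rt
Reagents that add atoms: none
Why: Oxidative cleavage of the 4-methoxybenzyl ether (hydride abstraction, then hydrolysis) under buffered conditions should spare the epoxide, the acylal and the tertiary bromide.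

Step 12
Reactants: 16 primary alcohol
Product: 17 carboxylic acid (C1 acid on the C3–CH2 arm)
Conditions: TEMPO (cat.), PhI(OAc)2, MeCN/H2O, rt
Reagents that add atoms: water, O
Why: Oxoammonium (TEMPO) oxidation of the primary alcohol through the aldehyde hydrate to the acid under near-neutral conditions.

Step 13
Reactants: 17 carboxylic acid
Product: 19 α-methyl diazo ketone (C3–CH2–C1(=O)–C10(=N2)–CH3), via mixed anhydride 18 (not isolated)
Conditions: i-BuOCOCl, Et3N, THF, −20 °C; then CH3CHN2, Et2O, −20 to 0 °C
Reagents that add atoms: diazoethane, CC=[N+]=[N-]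
Why: Acylation of diazoethane by the mixed carbonic anhydride (Arndt–Eistert-type diazo ketone synthesis) should proceed cleanly because no Michael acceptor is present to form a pyrazoline.

Step 14
Reactants: 19 α-methyl diazo ketone
Product: 21 bridged tetrahydrofuran-3-one (Ob–C10 and C9–C10 bonds formed; nine-membered ring Ob, C3–C10), via oxonium ylide 20 (not isolated)
Conditions: Rh2(O2CCPh3)4 (2 mol %), CH2Cl2 (high dilution), slow addition, −20 °C to rt
Reagents that add atoms: none
Why: The catalyst converts 19 into an electrophilic rhodium carbene at C10, which is attacked by a lone pair of Ob (five-membered ring closure by Ob–C10 bond formation) to give the bicyclic oxonium ylide 20. The O+–C9 bond then breaks, helped by the lactone oxygen on C9 and by the strain of the bridged ring, and C9 recombines with the enolate carbon C10 within the ion or radical pair; this is a Stevens [1,2]-shift, the established route from cyclic acetals and ethers with tethered diazo ketones to ether-bridged medium-ring ketones. C10 is thereby inserted between Ob and C9, so the eight-membered ring (Ob, C3–C9) becomes the nine-membered ring (Ob, C3–C10) by one-atom ring expansion, and the ten-membered carbocycle C1–C10 is closed by the same C9–C10 bond (collapse of a tethered pair, not a separate macrocyclisation). C10 is controlled by C3, because the six-carbon chain can span the five-membered ring only cis, so C9 ends on the face of C10 that matches C4 at C3 and the methyl group is exo; C9 migrates with retention because C10 arrives from the oxygen that leaves. The step needs O-attack to outrun 1,2-hydride shift, C–H insertion and cyclopropanation, and the [1,2]-shift to outrun [2,3]-shift and β-elimination: the bulky carboxylate ligands and low temperature slow the hydride shift, no C=C bond is present, Ob is not an allylic ether, and only C9 bears a cation-stabilising oxygen.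

Step 15
Reactants: 21 bridged tetrahydrofuran-3-one
Product: 22 3(2H)-furanone (C2=C3)
Conditions: IBX, DMSO/fluorobenzene, 70 °C
Reagents that add atoms: none
Why: IBX dehydrogenation through the only possible enol (towards C2, since C10 is quaternary) should give the C2=C3 bond, which is favoured as part of a vinylogous ester.

Step 16
Reactants: 22 3(2H)-furanone
Product: 25 target CNP0365569.2, via hydroxy δ-lactone 23 (not isolated), via C9 alcohol 24 (not isolated)
Conditions: DBU, MeCN, rt to 45 °C; then Ac2O, DMAP (cat.), 0 °C to rt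
Reagents that add atoms: acetic anhydride, CC(=O)OC(C)=O
Why: DBU removes the vinylogously acidic C4–H and the dienolate opens the C5–C6 epoxide (vinylogous E1cB) to give the ring-(Z) C4=C5 bond and the C6 hydroxyl with retained configuration, while the same base expels benzenesulfinate (E1cB) and HBr (E2) to unveil the α-methylene lactone and the methacrylate; the C6 oxygen should then attack C12 (five-membered ring closure, δ- to the more stable trans-fused γ-lactone) and the released C9 hydroxyl is acetylated in the same flask.

**Compound list**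

1 | 3-[(4-methoxybenzyl)oxy]propanal | COc1ccc(COCCC=O)cc1 | starting material
2 | (3S,4R)-1-[(4-methoxybenzyl)oxy]-4-methylhex-5-en-3-ol | COc1ccc(COCC[C@H](O)[C@H](C)C=C)cc1 | intermediate
3 | acrolein | C=CC=O | starting material
4 | tert-butyl acrylate | C=CC(=O)OC(C)(C)C | starting material
5 | tert-butyl 3-hydroxy-2-methylidenepent-4-enoate (racemic) | C=CC(O)C(=C)C(=O)OC(C)(C)C | intermediate
6 | tert-butyl (2Z)-2-(bromomethyl)penta-2,4-dienoate | C=C/C=C(\CBr)C(=O)OC(C)(C)C | intermediate
7 | (R)-2,2-dimethyl-1,3-dioxolane-4-carbaldehyde | CC1(C)OC[C@@H](O1)C=O | starting material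
8 | tert-butyl (3R,4S)-4-[(4R)-2,2-dimethyl-1,3-dioxolan-4-yl]-3-ethenyl-4-hydroxy-2-methylidenebutanoate | CC1(C)OC[C@@H](O1)[C@@H](O)[C@H](C=C)C(=C)C(=O)OC(C)(C)C | intermediate
9 | tert-butyl (3R,4S)-4-[(4R)-2,2-dimethyl-1,3-dioxolan-4-yl]-3-ethenyl-4-hydroxy-2-[(phenylsulfonyl)methyl]butanoate (C2 epimers) | CC1(C)OC[C@@H](O1)[C@@H](O)[C@H](C=C)C(CS(=O)(=O)c1ccccc1)C(=O)OC(C)(C)C | intermediate
10 | 2-bromo-2-methylpropanoate of 9 at the C8 oxygen | CC1(C)OC[C@@H](O1)[C@@H](OC(=O)C(C)(C)Br)[C@H](C=C)C(CS(=O)(=O)c1ccccc1)C(=O)OC(C)(C)C | intermediate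
11 | tert-butyl (3R,4S)-4-[(2-bromo-2-methylpropanoyl)oxy]-3-ethenyl-5-oxo-2-[(phenylsulfonyl)methyl]pentanoate | O=C[C@@H](OC(=O)C(C)(C)Br)[C@H](C=C)C(CS(=O)(=O)c1ccccc1)C(=O)OC(C)(C)C | intermediate (not isolated)
12 | lactol (pseudo-acid): 6-hydroxy-δ-lactone, C8 bromo ester and C7 vinyl trans, C9 anomers | OC1OC(=O)C(CS(=O)(=O)c2ccccc2)[C@@H](C=C)[C@@H]1OC(=O)C(C)(C)Br | intermediate
13 | acylal (pseudo-ester): oxygen of 2 on C9, trans to the C8 ester, cis to the C7 vinyl group | COc1ccc(COCC[C@H](O[C@H]2OC(=O)C(CS(=O)(=O)c3ccccc3)[C@@H](C=C)[C@@H]2OC(=O)C(C)(C)Br)[C@H](C)C=C)cc1 | intermediate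
14 | (5Z)-11-[(2-bromo-2-methylpropanoyl)oxy]-3-{2-[(4-methoxybenzyl)oxy]ethyl}-4-methyl-8-[(phenylsulfonyl)methyl]-2,10-dioxabicyclo[5.3.1]undec-5-en-9-one | COc1ccc(COCC[C@@H]2O[C@H]3OC(=O)C(CS(=O)(=O)c4ccccc4)[C@@H](/C=C\[C@H]2C)[C@@H]3OC(=O)C(C)(C)Br)cc1 | intermediate
15 | C5–C6 epoxide of 14, oxygen on the convex face | COc1ccc(COCC[C@@H]2O[C@H]3OC(=O)C(CS(=O)(=O)c4ccccc4)[C@@H]([C@@H]5O[C@@H]5[C@H]2C)[C@@H]3OC(=O)C(C)(C)Br)cc1 | intermediate
16 | primary alcohol (4-methoxybenzyl group of 15 removed) | OCC[C@@H]2O[C@H]3OC(=O)C(CS(=O)(=O)c4ccccc4)[C@@H]([C@@H]5O[C@@H]5[C@H]2C)[C@@H]3OC(=O)C(C)(C)Br | intermediate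
17 | carboxylic acid (C1 acid on the C3–CH2 arm) | OC(=O)C[C@@H]2O[C@H]3OC(=O)C(CS(=O)(=O)c4ccccc4)[C@@H]([C@@H]5O[C@@H]5[C@H]2C)[C@@H]3OC(=O)C(C)(C)Br | intermediate
18 | isobutyl carbonic mixed anhydride of 17 | CC(C)COC(=O)OC(=O)C[C@@H]2O[C@H]3OC(=O)C(CS(=O)(=O)c4ccccc4)[C@@H]([C@@H]5O[C@@H]5[C@H]2C)[C@@H]3OC(=O)C(C)(C)Br | intermediate (not isolated)
19 | α-methyl diazo ketone (3-diazo-2-oxobutyl arm on C3) | CC(=[N+]=[N-])C(=O)C[C@@H]2O[C@H]3OC(=O)C(CS(=O)(=O)c4ccccc4)[C@@H]([C@@H]5O[C@@H]5[C@H]2C)[C@@H]3OC(=O)C(C)(C)Br | intermediate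
20 | bicyclic oxonium ylide (Ob bonded to C3, C9 and C10) | C[C-]1C(=O)C[C@@H]2[O+]1[C@H]3OC(=O)C(CS(=O)(=O)c4ccccc4)[C@@H]([C@@H]5O[C@@H]5[C@H]2C)[C@@H]3OC(=O)C(C)(C)Br | intermediate (not isolated)
21 | bridged tetrahydrofuran-3-one: C10(CH3) bonded to Ob, C1 and C9; nine-membered ring Ob, C3–C10; C5–C6 epoxide; δ-lactone C9–O–C12; C8 bromo ester | C[C@@]12O[C@@H](CC1=O)[C@H](C)[C@H]3O[C@H]3[C@@H]4C(CS(=O)(=O)c5ccccc5)C(=O)O[C@H]2[C@H]4OC(=O)C(C)(C)Br | intermediate
22 | 3(2H)-furanone (C2=C3) derived from 21 | C[C@@]12OC(=CC1=O)[C@H](C)[C@H]3O[C@H]3[C@@H]4C(CS(=O)(=O)c5ccccc5)C(=O)O[C@H]2[C@H]4OC(=O)C(C)(C)Br | intermediate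
23 | hydroxy δ-lactone: (Z)-C4=C5, C6–OH, 9,12-δ-lactone with exocyclic methylene, C8 methacrylate | C[C@@]12OC(=CC1=O)/C(C)=C\[C@@H](O)[C@@H]4C(=C)C(=O)O[C@H]2[C@H]4OC(=O)C(C)=C | intermediate (not isolated)
24 | C9 alcohol: 6,12-γ-lactone, C8 methacrylate, free C9–OH (9-deacetyl target) | C=C(C)C(=O)O[C@H]1[C@H]2C(=C)C(=O)O[C@@H]2/C=C(/C)C2=CC(=O)[C@@](C)(O2)[C@H]1O | intermediate (not isolated)
25 | CNP0365569.2 (6R,7S,8S,9S,10S) | C=C(C)C(=O)O[C@H]1[C@H]2C(=C)C(=O)O[C@@H]2/C=C(/C)C2=CC(=O)[C@@](C)(O2)[C@H]1OC(C)=O | target

**Step count.** 16 steps in total. The longest linear sequence is 15 steps (steps 2–16, from acrolein and tert-butyl acrylate); step 1 is the short branch.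

**Steps most likely to fail**

Step 14 (key step). The carbene may be lost before Ob can add, chiefly by 1,2-hydride migration from its methyl group to give an enone, or by C–H insertion at C4. The fallback removes the methyl group from the carbene and introduces it after the ring expansion. It sets out from acid 17 through mixed anhydride 18, which is treated with TMSCHN2 to give the terminal diazo ketone F1. Rh2(OAc)4 should then effect the same ylide formation and [1,2]-shift to the C10-unsubstituted bridged ketone F2, and IBX should give the 10-desmethyl furanone F3. Its C10 enolate (LiN(SiMe3)2, one equivalent, THF, −78 °C) is methylated with MeI on the face away from the C9 bridge, which comes back to the route at furanone 22.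

Step 16. The cascade may stall or branch: the C4 proton may not align with the epoxide C–O bond for the vinylogous elimination, the δ- to γ-lactone transposition may be slow under base, or the C8 acyl group may migrate to the freed cis C9 hydroxyl before acetylation. The fallback opens the epoxide with electrophilic assistance and transposes the lactone under acid. It sets out from 22: TMSOTf/2,6-lutidine followed by DBU (epoxide to allylic silyl ether isomerisation, with loss of sulfinate and HBr) should give the C6 trimethylsilyl ether F4. HF·pyridine then releases alcohol 23, and camphorsulfonic acid in CH2Cl2 transposes the lactone, which comes back to the route at alcohol 24; this is acetylated as in step 16.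

Step 10. Facial selectivity in the epoxidation may be poor or inverted, which would put the C6 oxygen on the wrong face and lead to the cis-lactone series. The fallback delivers the oxygen anti to the electrophile. It sets out from alkene 14: NBS in aqueous THF should give the trans-bromohydrin F5 (bromonium ion on the face the peracid prefers, water from the other face), and K2CO3 in MeOH closes it with inversion at the bromide carbon, which comes back to the route at epoxide 15.

Further compounds
F1 | step 14 | terminal diazo ketone (3-diazo-2-oxopropyl arm on C3) | [N-]=[N+]=CC(=O)C[C@@H]2O[C@H]3OC(=O)C(CS(=O)(=O)c4ccccc4)[C@@H]([C@@H]5O[C@@H]5[C@H]2C)[C@@H]3OC(=O)C(C)(C)Br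
F2 | step 14 | 10-desmethyl bridged tetrahydrofuran-3-one | [C@@H]12O[C@@H](CC1=O)[C@H](C)[C@H]3O[C@H]3[C@@H]4C(CS(=O)(=O)c5ccccc5)C(=O)O[C@H]2[C@H]4OC(=O)C(C)(C)Br
F3 | step 14 | 10-desmethyl 3(2H)-furanone | [C@@H]12OC(=CC1=O)[C@H](C)[C@H]3O[C@H]3[C@@H]4C(CS(=O)(=O)c5ccccc5)C(=O)O[C@H]2[C@H]4OC(=O)C(C)(C)Br
F4 | step 16 | C6 trimethylsilyl ether of hydroxy δ-lactone 23 | C[C@@]12OC(=CC1=O)/C(C)=C\[C@@H](O[Si](C)(C)C)[C@@H]4C(=C)C(=O)O[C@H]2[C@H]4OC(=O)C(C)=C
F5 | step 10 | trans-bromohydrin of 14 (C6–OH, C5–Br) | COc1ccc(COCC[C@@H]2O[C@H]3OC(=O)C(CS(=O)(=O)c4ccccc4)[C@@H]([C@H](O)[C@@H](Br)[C@H]2C)[C@@H]3OC(=O)C(C)(C)Br)cc1
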